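**Plan**

1. Numbering used below: ring A = C1–C5 + C10 (C4 carries the gem-dimethyl group), ring B = C5–C10 (CH3 on C8 and C10), C11 = vinylic CH, arene C1'–C6' (C1' on C11, O-sulfate at C2', CHO at C3', OH at C4' and C5').
2. Retrosynthetic cuts, in order: O2'–SO3H and C3'–CHO (arene end game); C1–C10 (ring A, key step); C10–CH3; C9=C11; C3–C4.
3. Forward: the arene and ring B are bought, ring B as (S)-pulegone. C1–C3 are added to its isopropylidene carbon (which becomes C4) as a silyl-bearing allyl group, the arene is joined at C9 by aldol condensation, CH3 is added to the C10 carbonyl, and ring A closes last through C1–C10.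
4. Enabling feature: C10 is allylic to the exocyclic C9=C11 bond, and the aryl group on C11 carries oxygen at C2' and C4' (ortho and para). A cation at C10 is therefore an aryl-stabilised allyl cation; its capture at C10 by a tethered allylsilane makes the quaternary centre, ring A and the E-styrene in one event, and the tether (six- versus eight-membered ring) selects C10 over C11.
5. Stereochemistry: C8 comes from (S)-pulegone; C5 is set by base equilibration of the arylidene ketone (A(1,3) strain puts the C8 methyl axial and the side chain equatorial, cis); C10 and the trans ring fusion are set in the key step (attack anti to the axial C8 methyl); the E-alkene comes from the condensation.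
6. End game: hydrogenation of the ring-A alkene left by the allylsilane, ortho-lithiation/formylation, MOM removal, and O2'-sulfation under transient boronate protection of the catechol.

Key step: step 6

Assumption: the target is drawn as the free hydrogen sulfate; it would be released from its pyridinium salt on an acidic resin at the end, the salt being the form in which the compound would normally be stored.

**Route**

Step 1
Reactants: 1 allyltrimethylsilane
Product: 3 (E)-1,3-bis(trimethylsilyl)propene, via 1-(trimethylsilyl)allyllithium 2 (not isolated)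
Conditions: s-BuLi, TMEDA, THF, −78 °C; then Me3SiCl, −78 → 0 °C
Reagents that add atoms: chlorotrimethylsilane, C[Si](C)(C)Cl
Why: Allylic deprotonation gives the silyl-stabilised allyl anion, which should be silylated at its unhindered γ-carbon to the E-configured 1,3-disilylpropene (γ-silylation of a heteroatom-stabilised allyl anion).

Step 2
Reactants: 4 (S)-(−)-pulegone; 3 (E)-1,3-bis(trimethylsilyl)propene
Product: 6 (5S)-5-methyl-2-[2-methyl-3-(trimethylsilyl)pent-4-en-2-yl]cyclohexan-1-one, via trichlorotitanium enolate 5 (not isolated)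
Conditions: TiCl4 (1.1 equiv), 3 (2.5 equiv), CH2Cl2, −78 °C; then H2O
Reagents that add atoms: none
Why: In this Hosomi–Sakurai conjugate allylation the silyl-bearing γ-carbon of 3 should attack the β-carbon of the TiCl4-activated s-cis enone with loss of the allylic silyl group, so that C4 becomes quaternary and the new chain is itself an allylsilane; the ring α-carbon is equilibrated in step 4, the silyl-bearing carbon is an inconsequential mixture, and excess 3 at low temperature guards against a second allylation.

Step 3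
Reactants: 7 2,4,5-trihydroxybenzaldehyde
Product: 8 2,4,5-tris(methoxymethoxy)benzaldehyde
Conditions: MOMCl (3.6 equiv), i-Pr2NEt, CH2Cl2, 0 → 25 °C, argon
Reagents that add atoms: chloromethyl methyl ether, COCCl
Why: O-Alkylation of the three phenols gives acetal ethers that survive base, organolithiums and brief Lewis acid at low temperature and later direct the ortho-lithiation.

Step 4
Reactants: 6 (5S)-5-methyl-2-[2-methyl-3-(trimethylsilyl)pent-4-en-2-yl]cyclohexan-1-one; 8 2,4,5-tris(methoxymethoxy)benzaldehyde
Product: 10 (2E,3S,6S)-3-methyl-6-[2-methyl-3-(trimethylsilyl)pent-4-en-2-yl]-2-{[2,4,5-tris(methoxymethoxy)phenyl]methylidene}cyclohexan-1-one, via aldol adduct 9 (not isolated)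
Conditions: NaOEt (0.5 equiv), EtOH, 25 → 50 °C
Reagents that add atoms: none
Why: Claisen–Schmidt condensation at the only enolisable CH2 should give the E-arylidene ketone (aryl anti to C=O), and under the equilibrating base the α-stereocentre C5 should settle cis to the C8 methyl, because A(1,3) strain with the arylidene forces that methyl axial and the bulky side chain then takes the equatorial position.

Step 5
Reactants: 10 the arylidene ketone of step 4
Product: 11 (2E,3S,6S)-1,3-dimethyl-6-[2-methyl-3-(trimethylsilyl)pent-4-en-2-yl]-2-{[2,4,5-tris(methoxymethoxy)phenyl]methylidene}cyclohexan-1-ol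
Conditions: MeLi, anhydrous CeCl3, THF, −78 → −20 °C; aq NH4Cl
Reagents that add atoms: methyllithium, [Li]C
Why: 1,2-Addition of the weakly basic methylcerium reagent to the hindered enone carbonyl (organocerium carbonyl addition) should give the tertiary allylic carbinol, whose new configuration is irrelevant because the centre is ionised in step 6.

Step 6
Reactants: 11 the tertiary allylic carbinol of step 5
Product: 13 (1E,2S,4aS,8aS)-2,5,5,8a-tetramethyl-1-{[2,4,5-tris(methoxymethoxy)phenyl]methylidene}-1,2,3,4,4a,5,8,8a-octahydronaphthalene, via allyl cation 12 (not isolated)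
Conditions: Me3SiOTf (10 mol %), 2,6-di-tert-butyl-4-methylpyridine (20 mol %), CH2Cl2, −78 → −40 °C
Reagents that add atoms: none
Why: The silyl triflate should ionise the tertiary allylic carbinol to cation 12, whose charge is spread over C10, C9–C11 and the 2',4'-dioxygenated ring; the terminal allylsilane carbon C1 then adds to C10, and the β-silyl cation loses Me3Si+ (which carries the chain) to leave the C2=C3 and C9=C11 double bonds. The closest known reaction type is the intramolecular Hosomi–Sakurai reaction, that is, an allylsilane-terminated cation–olefin cyclisation onto an allylic cation made from a tertiary allylic alcohol. Ring A closes as a six-membered ring, 6-endo-trig with respect to the allylsilane double bond and exo with respect to the allyl cation, whose C9=C11 part stays outside as the styrene. The new quaternary centre C10 is controlled by ring B: A(1,3) strain with the aryl-bearing C11 keeps the C8 methyl axial and so the cis C5 side chain equatorial, the axial methyl screens the β-face of C10, and C1 should add from the α-face through a chair-like array, which is the trans ring fusion with the C10 methyl syn to the C8 methyl, the counterpart of the equatorial closure by which monocyclic terpenoid cations give trans-decalins. Attack at C10 rather than at benzylic C11 is secured by ring size (six against eight), the E geometry by the same A(1,3) strain that holds the aryl group on the C8 side, and both epimers at the silyl-bearing carbon converge because that carbon becomes sp2.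

Step 7
Reactants: 13 the ring-A alkene of step 6
Product: 14 (1E,2S,4aS,8aS)-2,5,5,8a-tetramethyl-1-{[2,4,5-tris(methoxymethoxy)phenyl]methylidene}decahydronaphthalene
Conditions: H2 (3 atm), RhCl(PPh3)3 (5 mol %), benzene–EtOH, 25 °C
Reagents that add atoms: none
Why: Homogeneous hydrogenation with the bulky rhodium catalyst should saturate the cis-disubstituted ring-A alkene and leave the trisubstituted styrene, shielded by quaternary C10 and the axial C8 methyl, untouched (sterically controlled chemoselective hydrogenation).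

Step 8
Reactants: 14 the saturated decalin of step 7
Product: 16 2,3,6-tris(methoxymethoxy)-5-{(E)-[(2S,4aS,8aS)-2,5,5,8a-tetramethyloctahydronaphthalen-1(2H)-ylidene]methyl}benzaldehyde, via aryllithium 15 (not isolated)
Conditions: n-BuLi, TMEDA, THF, −78 → −20 °C; then DMF, −78 → 0 °C; aq NH4Cl
Reagents that add atoms: N,N-dimethylformamide, CN(C)C=O
Why: Directed ortho-metalation should remove the aryl proton flanked by two OMOM groups (C3'), the most acidic one, and the aryllithium is formylated by DMF.

Step 9
Reactants: 16 the tris-MOM aldehyde of step 8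
Product: 17 2,3,6-trihydroxy-5-{(E)-[(2S,4aS,8aS)-2,5,5,8a-tetramethyloctahydronaphthalen-1(2H)-ylidene]methyl}benzaldehyde
Conditions: HCl (0.5 M), MeOH, 0 → 25 °C, argon
Reagents that add atoms: none
Why: Acid-catalysed acetal exchange should pass the three MOM groups to methanol, with dilute acid and low temperature chosen so that the freed O2'–H does not add to the acid-sensitive styrene.

Step 10
Reactants: 17 the trihydroxy aldehyde of step 9
Product: 20 2-formyl-3,4-dihydroxy-6-{(E)-[(2S,4aS,8aS)-2,5,5,8a-tetramethyloctahydronaphthalen-1(2H)-ylidene]methyl}phenyl hydrogen sulfate, via cyclic phenylboronate 18 (not isolated), via sulfated boronate 19 (not isolated)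
Conditions: PhB(OH)2 (1.05 equiv), 4 Å molecular sieves, pyridine, 25 °C; then SO3·pyridine (3 equiv), 40 °C; then H2O; sulfonic acid resin (H+ form)
Reagents that add atoms: sulfur trioxide–pyridine complex, O=S(=O)([O-])[n+]1ccccc1
Why: The 4',5'-catechol should be masked in the flask as its five-membered phenylboronate so that only O2'–H is sulfated by SO3·pyridine (phenol O-sulfation under transient boronate protection), after which water hydrolyses the boronate.

**Compound list**

1 | allyltrimethylsilane | C=CC[Si](C)(C)C | starting material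
2 | 1-(trimethylsilyl)allyllithium (not isolated) | [Li]C(C=C)[Si](C)(C)C | intermediate
3 | (E)-1,3-bis(trimethylsilyl)propene | C[Si](C)(C)C/C=C/[Si](C)(C)C | intermediate
4 | (S)-(−)-pulegone | C[C@H]1CCC(=C(C)C)C(=O)C1 | starting material
5 | trichlorotitanium enolate of 6 (not isolated) | C[C@H]1CCC(C(C)(C)C(C=C)[Si](C)(C)C)=C(O[Ti](Cl)(Cl)Cl)C1 | intermediate
6 | (5S)-5-methyl-2-[2-methyl-3-(trimethylsilyl)pent-4-en-2-yl]cyclohexan-1-one, mixture of epimers at ring C2 and at the silyl-bearing carbon | C[C@H]1CCC(C(C)(C)C(C=C)[Si](C)(C)C)C(=O)C1 | intermediate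
7 | 2,4,5-trihydroxybenzaldehyde | O=Cc1cc(O)c(O)cc1O | starting material
8 | 2,4,5-tris(methoxymethoxy)benzaldehyde | O=Cc1cc(OCOC)c(OCOC)cc1OCOC | intermediate
9 | β-hydroxy ketone from 6 and 8, aldol adduct (not isolated) | C[C@H]1CCC(C(C)(C)C(C=C)[Si](C)(C)C)C(=O)C1C(O)c1cc(OCOC)c(OCOC)cc1OCOC | intermediate
10 | (2E,3S,6S)-3-methyl-6-[2-methyl-3-(trimethylsilyl)pent-4-en-2-yl]-2-{[2,4,5-tris(methoxymethoxy)phenyl]methylidene}cyclohexan-1-one, ring methyl and side chain cis, epimers at the silyl-bearing carbon | C[C@H]1CC[C@@H](C(C)(C)C(C=C)[Si](C)(C)C)C(=O)/C1=C/c1cc(OCOC)c(OCOC)cc1OCOC | intermediate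
11 | (2E,3S,6S)-1,3-dimethyl-6-[2-methyl-3-(trimethylsilyl)pent-4-en-2-yl]-2-{[2,4,5-tris(methoxymethoxy)phenyl]methylidene}cyclohexan-1-ol, epimers at C1 and at the silyl-bearing carbon | C[C@H]1CC[C@@H](C(C)(C)C(C=C)[Si](C)(C)C)C(C)(O)/C1=C/c1cc(OCOC)c(OCOC)cc1OCOC | intermediate
12 | aryl-stabilised allyl cation from 11, triflate ion pair (not isolated) | C[C@H]1CC[C@@H](C(C)(C)C(C=C)[Si](C)(C)C)[C+](C)/C1=C/c1cc(OCOC)c(OCOC)cc1OCOC.[O-]S(=O)(=O)C(F)(F)F | intermediate
13 | (1E,2S,4aS,8aS)-2,5,5,8a-tetramethyl-1-{[2,4,5-tris(methoxymethoxy)phenyl]methylidene}-1,2,3,4,4a,5,8,8a-octahydronaphthalene, trans-fused | C[C@H]1CC[C@H]2C(C)(C)C=CC[C@]2(C)/C1=C/c1cc(OCOC)c(OCOC)cc1OCOC | intermediate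
14 | (1E,2S,4aS,8aS)-2,5,5,8a-tetramethyl-1-{[2,4,5-tris(methoxymethoxy)phenyl]methylidene}decahydronaphthalene | C[C@H]1CC[C@H]2C(C)(C)CCC[C@]2(C)/C1=C/c1cc(OCOC)c(OCOC)cc1OCOC | intermediate
15 | aryllithium from 14, lithium at C3' between two OMOM groups (not isolated) | C[C@H]1CC[C@H]2C(C)(C)CCC[C@]2(C)/C1=C/c1cc(OCOC)c(OCOC)c([Li])c1OCOC | intermediate
16 | 2,3,6-tris(methoxymethoxy)-5-{(E)-[(2S,4aS,8aS)-2,5,5,8a-tetramethyloctahydronaphthalen-1(2H)-ylidene]methyl}benzaldehyde | C[C@H]1CC[C@H]2C(C)(C)CCC[C@]2(C)/C1=C/c1cc(OCOC)c(OCOC)c(C=O)c1OCOC | intermediate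
17 | 2,3,6-trihydroxy-5-{(E)-[(2S,4aS,8aS)-2,5,5,8a-tetramethyloctahydronaphthalen-1(2H)-ylidene]methyl}benzaldehyde | C[C@H]1CC[C@H]2C(C)(C)CCC[C@]2(C)/C1=C/c1cc(O)c(O)c(C=O)c1O | intermediate
18 | 4',5'-O-phenylboronate of 17, 2-phenyl-1,3,2-benzodioxaborole (not isolated) | C[C@H]1CC[C@H]2C(C)(C)CCC[C@]2(C)/C1=C/c1cc2OB(c3ccccc3)Oc2c(C=O)c1O | intermediate
19 | 2'-O-sulfate of 18 as pyridinium salt (not isolated) | C[C@H]1CC[C@H]2C(C)(C)CCC[C@]2(C)/C1=C/c1cc2OB(c3ccccc3)Oc2c(C=O)c1OS(=O)(=O)[O-].c1cc[nH+]cc1 | intermediate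
20 | 2-formyl-3,4-dihydroxy-6-{(E)-[(2S,4aS,8aS)-2,5,5,8a-tetramethyloctahydronaphthalen-1(2H)-ylidene]methyl}phenyl hydrogen sulfate | C[C@H]1CC[C@H]2C(C)(C)CCC[C@]2(C)/C1=C/c1cc(O)c(O)c(C=O)c1OS(=O)(=O)O | target

**Step count**

Total: 10 steps. Longest linear sequence: 9 steps (steps 1, 2, 4, 5, 6, 7, 8, 9, 10); step 3 is the side branch.

**Steps most likely to fail**

Step 6. The tether has to deliver C1 to the α-face of C10 from an equatorial side chain, and facial selection could instead follow the torsionally easier path to a cis ring fusion. The silyl epimer that cannot use the chair-like anti arrangement may close slowly. The cation may also lose a proton to dienes (which would erase C5), be protodesilylated, or be captured by the ortho oxygen after rotation about C9–C11. The fallback sets out from 4 and comes back at 13; it removes the tether from the stereo-determining step, keeps ring A as the last ring, and closes it by metathesis. CuI-catalysed conjugate addition of vinylmagnesium bromide to 4 should give (5S)-5-methyl-2-(2-methylbut-3-en-2-yl)cyclohexan-1-one F1. Claisen–Schmidt condensation with 8 under the conditions of step 4 should give the cis arylidene ketone (2E,3S,6S)-3-methyl-6-(2-methylbut-3-en-2-yl)-2-{[2,4,5-tris(methoxymethoxy)phenyl]methylidene}cyclohexan-1-one F2, and MeLi/CeCl3 the carbinol (2E,3S,6S)-1,3-dimethyl-6-(2-methylbut-3-en-2-yl)-2-{[2,4,5-tris(methoxymethoxy)phenyl]methylidene}cyclohexan-1-ol F3. An intermolecular Hosomi–Sakurai allylation of the same kind of allyl cation (allyltrimethylsilane, Me3SiOTf, CH2Cl2, −78 °C), now free to approach anti to the axial C8 methyl, should give (1S,2E,3S,6S)-1,3-dimethyl-6-(2-methylbut-3-en-2-yl)-1-(prop-2-en-1-yl)-2-{[2,4,5-tris(methoxymethoxy)phenyl]methylidene}cyclohexane F4. Ring-closing metathesis of its allyl and 1,1-dimethylallyl groups (second-generation Grubbs catalyst, CH2Cl2, 40 °C) then closes ring A to 13.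

Step 2. Addition of the hindered, silyl-bearing carbon of 3 to a β,β-disubstituted enone may be sluggish, the product allylsilane may be allylated a second time, and the Lewis acid may isomerise the enone. The fallback sets out from 4 and comes back at 14; it replaces the allylsilane terminator by a masked methyl ketone that is put on with a small nucleophile. Mukaiyama–Michael addition of 2-(trimethylsilyloxy)propene (TiCl4, CH2Cl2, −78 °C) should give the diketone (5S)-5-methyl-2-(2-methyl-4-oxopentan-2-yl)cyclohexan-1-one F5. The unhindered methyl ketone is protected (ethylene glycol, PPTS, benzene, reflux) as (5S)-5-methyl-2-[2-methyl-1-(2-methyl-1,3-dioxolan-2-yl)propan-2-yl]cyclohexan-1-one F6. Condensation with 8 as in step 4 should give (2E,3S,6S)-3-methyl-6-[2-methyl-1-(2-methyl-1,3-dioxolan-2-yl)propan-2-yl]-2-{[2,4,5-tris(methoxymethoxy)phenyl]methylidene}cyclohexan-1-one F7, and MeLi/CeCl3 the corresponding 1-methyl carbinol (2E,3S,6S)-1,3-dimethyl-6-[2-methyl-1-(2-methyl-1,3-dioxolan-2-yl)propan-2-yl]-2-{[2,4,5-tris(methoxymethoxy)phenyl]methylidene}cyclohexan-1-ol F8. With Me3SiOTf (catalytic, CH2Cl2, −40 °C) the ketal opens to its enol ether, whose terminal carbon captures the allyl cation at C10, and aqueous work-up should give the ring-A ketone (4aS,7S,8E,8aS)-4,4,7,8a-tetramethyl-8-{[2,4,5-tris(methoxymethoxy)phenyl]methylidene}octahydronaphthalen-2(1H)-one F9. Wolff–Kishner reduction (N2H4·H2O, KOH, diethylene glycol, 200 °C) removes the ring-A carbonyl and gives 14.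

Step 10. The boronate may exchange under the sulfation conditions so that a catechol oxygen is sulfated, the hydrogen-bonded O2'–H may react incompletely, and the sulfate may be lost during acidification. The fallback sets out from 17 and comes back at 20; it uses an isolable catechol protecting group removed by fluoride. t-Bu2Si(OTf)2 with 2,6-lutidine (CH2Cl2, 0 °C) should bridge the 4',5'-catechol to give the 4',5'-O-di-tert-butylsilylene derivative of 17 F10. SO3·pyridine (pyridine, 40 °C) sulfates the remaining phenol to the 2'-O-sulfate of the silylene F11. Bu4NF buffered with AcOH (THF, 0 °C) removes the silylene, and the acidic resin gives 20.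

**Further compounds**

F1 | step 6 | (5S)-5-methyl-2-(2-methylbut-3-en-2-yl)cyclohexan-1-one, epimers at C2 | C[C@H]1CCC(C(C)(C)C=C)C(=O)C1
F2 | step 6 | (2E,3S,6S)-3-methyl-6-(2-methylbut-3-en-2-yl)-2-{[2,4,5-tris(methoxymethoxy)phenyl]methylidene}cyclohexan-1-one | C[C@H]1CC[C@@H](C(C)(C)C=C)C(=O)/C1=C/c1cc(OCOC)c(OCOC)cc1OCOC
F3 | step 6 | (2E,3S,6S)-1,3-dimethyl-6-(2-methylbut-3-en-2-yl)-2-{[2,4,5-tris(methoxymethoxy)phenyl]methylidene}cyclohexan-1-ol, epimers at C1 | C[C@H]1CC[C@@H](C(C)(C)C=C)C(C)(O)/C1=C/c1cc(OCOC)c(OCOC)cc1OCOC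
F4 | step 6 | (1S,2E,3S,6S)-1,3-dimethyl-6-(2-methylbut-3-en-2-yl)-1-(prop-2-en-1-yl)-2-{[2,4,5-tris(methoxymethoxy)phenyl]methylidene}cyclohexane | C[C@H]1CC[C@@H](C(C)(C)C=C)[C@](C)(CC=C)/C1=C/c1cc(OCOC)c(OCOC)cc1OCOC
F5 | step 2 | (5S)-5-methyl-2-(2-methyl-4-oxopentan-2-yl)cyclohexan-1-one, epimers at C2 | C[C@H]1CCC(C(C)(C)CC(C)=O)C(=O)C1
F6 | step 2 | (5S)-5-methyl-2-[2-methyl-1-(2-methyl-1,3-dioxolan-2-yl)propan-2-yl]cyclohexan-1-one, epimers at C2 | C[C@H]1CCC(C(C)(C)CC2(C)OCCO2)C(=O)C1
F7 | step 2 | (2E,3S,6S)-3-methyl-6-[2-methyl-1-(2-methyl-1,3-dioxolan-2-yl)propan-2-yl]-2-{[2,4,5-tris(methoxymethoxy)phenyl]methylidene}cyclohexan-1-one | C[C@H]1CC[C@@H](C(C)(C)CC2(C)OCCO2)C(=O)/C1=C/c1cc(OCOC)c(OCOC)cc1OCOC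
F8 | step 2 | (2E,3S,6S)-1,3-dimethyl-6-[2-methyl-1-(2-methyl-1,3-dioxolan-2-yl)propan-2-yl]-2-{[2,4,5-tris(methoxymethoxy)phenyl]methylidene}cyclohexan-1-ol, epimers at C1 | C[C@H]1CC[C@@H](C(C)(C)CC2(C)OCCO2)C(C)(O)/C1=C/c1cc(OCOC)c(OCOC)cc1OCOC
F9 | step 2 | (4aS,7S,8E,8aS)-4,4,7,8a-tetramethyl-8-{[2,4,5-tris(methoxymethoxy)phenyl]methylidene}octahydronaphthalen-2(1H)-one | C[C@H]1CC[C@H]2C(C)(C)CC(=O)C[C@]2(C)/C1=C/c1cc(OCOC)c(OCOC)cc1OCOC
F10 | step 10 | 4',5'-O-di-tert-butylsilylene derivative of 17 | C[C@H]1CC[C@H]2C(C)(C)CCC[C@]2(C)/C1=C/c1cc2O[Si](C(C)(C)C)(C(C)(C)C)Oc2c(C=O)c1O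
F11 | step 10 | 2'-O-sulfate of F10, hydrogen sulfate form | C[C@H]1CC[C@H]2C(C)(C)CCC[C@]2(C)/C1=C/c1cc2O[Si](C(C)(C)C)(C(C)(C)C)Oc2c(C=O)c1OS(=O)(=O)O
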